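**Strategy**

The quinone ring is cut across C4–C5 and C1–C6 (numbering: C1=O between C2–CH3 and C6–side chain; C4=O between C3–H and C5–H). C5–H and C6–alkyl are read as the imprint of a terminal alkyne, C4/C3/C2 as a propenyl(methoxy)carbene ligand and C1 as a carbonyl ligand on chromium. A Dötz benzannulation with oxidative work-up in the same flask therefore builds the 2-methyl-6-alkylbenzoquinone in the last step from a skipped enyne that already carries the whole polyene chain and the (R)-lactone. That enyne comes from farnesyl bromide and a CBS-derived lactone phosphonate, joined by a Z-selective Still–Gennari olefination.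

Key step: step 10

Assumption: the lactone stereocentre is read as (R) and the alkylidene double bond as (Z) (side chain cis to the lactone carbonyl); bis(2,2,2-trifluoroethyl) phosphorochloridate is taken as a purchasable reagent.

**Route**

Step 1
Reactants: 1 (2E,6E)-farnesyl bromide; 2 ethynyltrimethylsilane
Product: 4 trimethyl[(4E,8E)-5,9,13-trimethyltetradeca-4,8,12-trien-1-yn-1-yl]silane, via alkynylmagnesium bromide 3 (not isolated)
Conditions: 2, EtMgBr, THF, 0 °C to rt; then CuBr·SMe2 (5 mol%), 1, THF, 50 °C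
Reagents that add atoms: none
Why: Copper-catalysed SN2 coupling of an alkynyl Grignard reagent with a primary allylic bromide should give the skipped enyne with the (E)-alkenes untouched, the silyl cap preventing a second allylation.

Step 2
Reactants: 4 silylated trienyne
Product: 5 (6E,10E)-3-bromo-2,6,10-trimethyl-14-(trimethylsilyl)tetradeca-6,10-dien-13-yn-2-ol (racemic)
Conditions: NBS (1.1 equiv), THF/H2O (3:1), 0 °C
Reagents that add atoms: N-bromosuccinimide, O=C1CCC(=O)N1Br; water, O
Why: Bromohydrin formation in aqueous THF should occur selectively at the exposed terminal trisubstituted alkene of the coiled polyene, with Markovnikov attack of water at the tertiary carbon and no reaction at the silyl alkyne.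

Step 3
Reactants: 5 bromohydrin
Product: 7 2,2-dimethyl-3-[(3E,7E)-3,7-dimethylundeca-3,7-dien-10-yn-1-yl]oxirane (racemic), via silylated epoxide 6 (not isolated)
Conditions: K2CO3, MeOH, rt
Reagents that add atoms: none
Why: Intramolecular Williamson closure of the bromohydrin gives the epoxide, and the same mild base should protodesilylate the alkynylsilane without isomerising the skipped enyne.

Step 4
Reactants: 7 epoxy enyne
Product: 8 (4E,8E)-4,8-dimethyldodeca-4,8-dien-11-ynal
Conditions: H5IO6, THF/H2O, 0 °C
Reagents that add atoms: none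
Why: Periodic acid opens the trisubstituted epoxide at its tertiary carbon and cleaves the resulting glycol (Malaprade cleavage), so the aldehyde keeps the epoxide oxygen while acetone is lost and the alkenes and alkyne are untouched.

Step 5
Reactants: 9 methyl 5-chloro-5-oxopentanoate; 10 isopropenylmagnesium bromide
Product: 11 methyl 6-methyl-5-oxohept-6-enoate
Conditions: CuI (10 mol%), THF, −78 °C, slow addition of 10
Reagents that add atoms: none
Why: Copper-catalysed acylation of a Grignard reagent by an acid chloride at −78 °C should be far faster than attack on the methyl ester or on the α-branched enone product.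

Step 6
Reactants: 11 enone ester
Product: 13 (6R)-6-(prop-1-en-2-yl)oxan-2-one, via hydroxy ester 12 (not isolated)
Conditions: (S)-2-methyl-CBS-oxazaborolidine (20 mol%), catecholborane, toluene, −78 °C; work-up; PPTS (cat.), toluene, 60 °C
Reagents that add atoms: none
Why: In the Corey–Bakshi–Shibata reduction the (S)-oxazaborolidine binds the ketone with the isopropenyl group as the large substituent, so hydride is delivered to the face that gives the (R)-carbinol, and mild acid then closes the δ-lactone by transesterification without touching that centre.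

Step 7
Reactants: 13 (R)-lactone
Product: 15 bis(2,2,2-trifluoroethyl) [(6R)-2-oxo-6-(prop-1-en-2-yl)oxan-3-yl]phosphonate (mixture of C3 epimers), via enol phosphate 14 (not isolated)
Conditions: LiN(iPr)2 (1.1 equiv), THF, −78 °C; ClP(O)(OCH2CF3)2; then LiN(iPr)2 (2.2 equiv), −78 to 0 °C; dilute HCl
Reagents that add atoms: bis(2,2,2-trifluoroethyl) phosphorochloridate, O=P(Cl)(OCC(F)(F)F)OCC(F)(F)F
Why: O-phosphorylation of the lactone enolate followed by base-induced 1,3 O-to-C phosphoryl migration (vinyl phosphate to phosphonate rearrangement) should be driven by formation of the stabilised phosphonate enolate, and the new C3 centre is inconsequential because it is destroyed in step 8.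

Step 8
Reactants: 8 enyne aldehyde; 15 lactone phosphonate
Product: 16 (3Z,6R)-3-[(4E,8E)-4,8-dimethyldodeca-4,8-dien-11-yn-1-ylidene]-6-(prop-1-en-2-yl)oxan-2-one
Conditions: 15, KN(SiMe3)2, 18-crown-6, THF, −78 °C; then 8, −78 °C
Reagents that add atoms: none
Why: In this Still–Gennari variant of the Horner–Wadsworth–Emmons reaction the electron-poor trifluoroethyl phosphonate and the crown-separated potassium ion make elimination from the kinetic adduct faster than its reversal, which should place the aldehyde chain cis to the lactone carbonyl, i.e. the (Z)-alkylidene lactone, with the minor (E)-isomer removed by chromatography.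

Step 9
Reactants: 17 (E)-1-bromoprop-1-ene; 18 Cr(CO)6
Product: 21 pentacarbonyl[(2E)-1-methoxybut-2-en-1-ylidene]chromium, via propenyllithium 19 (not isolated), via lithium acylchromate 20 (not isolated)
Conditions: t-BuLi (2 equiv), Et2O, −78 °C; Cr(CO)6, Et2O, 0 °C to rt; Me3OBF4, CH2Cl2, 0 °C
Reagents that add atoms: trimethyloxonium tetrafluoroborate, C[O+](C)C.F[B-](F)(F)F
Why: This is the Fischer carbene synthesis, in which lithium–bromine exchange with retention of alkene geometry, addition of the alkenyllithium to a carbonyl ligand and O-methylation of the acylmetalate should give the alkenyl(methoxy)carbene complex.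

Step 10
Reactants: 16 enyne lactone; 21 propenyl(methoxy)carbene chromium complex (1.5 equiv)
Product: 24 (3Z,6R)-3-[(4E,8E)-4,8-dimethyl-10-(5-methyl-3,6-dioxocyclohexa-1,4-dien-1-yl)deca-4,8-dien-1-ylidene]-6-(prop-1-en-2-yl)oxan-2-one (target), via phenol chromium tricarbonyl complex 22 (not isolated), via para-methoxyphenol 23 (not isolated)
Conditions: THF (0.05 M), 50 °C, argon; then (NH4)2Ce(NO3)6, MeCN/H2O, 0 °C
Reagents that add atoms: water, O
Why: Thermal loss of one CO from 21 lets the terminal alkyne of 16 insert into the Cr=C bond with its unsubstituted terminus bonding to the carbene carbon (quinone C4–C5 bond), and CO insertion into the resulting vinylcarbene joins a carbonyl ligand to the substituted alkyne carbon (C1–C6 bond) to give a chromium-bound dienylketene. 6π-Electrocyclization of that ketene onto the propenyl terminus (C1–C2 bond) and tautomerization close the only new ring as a formal [3+2+1] annulation, the Dötz benzannulation, which is the directly applicable known reaction type for alkenyl(alkoxy)carbene complexes and terminal alkynes. The oxidant then strips zerovalent chromium from arene complex 22 and oxidizes the freed para-methoxyphenol 23 in the same flask, water replacing the methoxy group, so the quinone level is reached without a separate step. No stereocentre is formed, and the (R)-lactone centre and the chain double bonds should be spectators under neutral thermal conditions and a brief cold oxidation. The step needs regioselectivity for 2,6- over 2,5-substitution, which the steric bias of a terminal alkyne secures by placing the large propargylic chain next to the CO-derived carbon. It also needs chemoselectivity for the alkyne over the alkenes, which rests on alkyne insertion at 50 °C being much faster than cyclopropanation by an alkoxycarbene complex.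

**Compound list**

1 | (2E,6E)-farnesyl bromide | CC(C)=CCC/C(C)=C/CC/C(C)=C/CBr | starting material
2 | ethynyltrimethylsilane | C#C[Si](C)(C)C | starting material
3 | [(trimethylsilyl)ethynyl]magnesium bromide | C[Si](C)(C)C#C[Mg]Br | intermediate
4 | trimethyl[(4E,8E)-5,9,13-trimethyltetradeca-4,8,12-trien-1-yn-1-yl]silane | CC(C)=CCC/C(C)=C/CC/C(C)=C/CC#C[Si](C)(C)C | intermediate
5 | (6E,10E)-3-bromo-2,6,10-trimethyl-14-(trimethylsilyl)tetradeca-6,10-dien-13-yn-2-ol (racemic) | CC(C)(O)C(Br)CC/C(C)=C/CC/C(C)=C/CC#C[Si](C)(C)C | intermediate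
6 | {(4E,8E)-11-(3,3-dimethyloxiran-2-yl)-5,9-dimethylundeca-4,8-dien-1-yn-1-yl}trimethylsilane (racemic) | CC1(C)OC1CC/C(C)=C/CC/C(C)=C/CC#C[Si](C)(C)C | intermediate
7 | 2,2-dimethyl-3-[(3E,7E)-3,7-dimethylundeca-3,7-dien-10-yn-1-yl]oxirane (racemic) | CC1(C)OC1CC/C(C)=C/CC/C(C)=C/CC#C | intermediate
8 | (4E,8E)-4,8-dimethyldodeca-4,8-dien-11-ynal | O=CCC/C(C)=C/CC/C(C)=C/CC#C | intermediate
9 | methyl 5-chloro-5-oxopentanoate | COC(=O)CCCC(=O)Cl | starting material
10 | isopropenylmagnesium bromide | C=C(C)[Mg]Br | starting material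
11 | methyl 6-methyl-5-oxohept-6-enoate | COC(=O)CCCC(=O)C(C)=C | intermediate
12 | methyl (5R)-5-hydroxy-6-methylhept-6-enoate | C=C(C)[C@H](O)CCCC(=O)OC | intermediate
13 | (6R)-6-(prop-1-en-2-yl)oxan-2-one | C=C(C)[C@H]1CCCC(=O)O1 | intermediate
14 | (2R)-2-(prop-1-en-2-yl)-3,4-dihydro-2H-pyran-6-yl bis(2,2,2-trifluoroethyl) phosphate | C=C(C)[C@H]1CCC=C(OP(=O)(OCC(F)(F)F)OCC(F)(F)F)O1 | intermediate
15 | bis(2,2,2-trifluoroethyl) [(6R)-2-oxo-6-(prop-1-en-2-yl)oxan-3-yl]phosphonate (C3 epimers) | C=C(C)[C@H]1CCC(P(=O)(OCC(F)(F)F)OCC(F)(F)F)C(=O)O1 | intermediate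
16 | (3Z,6R)-3-[(4E,8E)-4,8-dimethyldodeca-4,8-dien-11-yn-1-ylidene]-6-(prop-1-en-2-yl)oxan-2-one | C=C(C)[C@H]1CC/C(=C/CC/C(C)=C/CC/C(C)=C/CC#C)C(=O)O1 | intermediate
17 | (E)-1-bromoprop-1-ene | C/C=C/Br | starting material
18 | hexacarbonylchromium, Cr(CO)6 | O=C=[Cr](=C=O)(=C=O)(=C=O)(=C=O)=C=O | starting material
19 | (E)-prop-1-enyllithium | C/C=C/[Li] | intermediate
20 | pentacarbonyl[(2E)-1-(lithiooxy)but-2-en-1-ylidene]chromium | C/C=C/C(O[Li])=[Cr](=C=O)(=C=O)(=C=O)(=C=O)=C=O | intermediate
21 | pentacarbonyl[(2E)-1-methoxybut-2-en-1-ylidene]chromium | COC(/C=C/C)=[Cr](=C=O)(=C=O)(=C=O)(=C=O)=C=O | intermediate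
22 | tricarbonylchromium complex of phenol 23 (Cr(CO)3 bound η6 to the arene, drawn as two parts) | C=C(C)[C@H]1CC/C(=C/CC/C(C)=C/CC/C(C)=C/Cc2cc(OC)cc(C)c2O)C(=O)O1.O=C=[Cr](=C=O)=C=O | intermediate
23 | (3Z,6R)-3-[(4E,8E)-10-(2-hydroxy-5-methoxy-3-methylphenyl)-4,8-dimethyldeca-4,8-dien-1-ylidene]-6-(prop-1-en-2-yl)oxan-2-one | C=C(C)[C@H]1CC/C(=C/CC/C(C)=C/CC/C(C)=C/Cc2cc(OC)cc(C)c2O)C(=O)O1 | intermediate
24 | (3Z,6R)-3-[(4E,8E)-4,8-dimethyl-10-(5-methyl-3,6-dioxocyclohexa-1,4-dien-1-yl)deca-4,8-dien-1-ylidene]-6-(prop-1-en-2-yl)oxan-2-one | C=C(C)[C@H]1CC/C(=C/CC/C(C)=C/CC/C(C)=C/CC2=CC(=O)C=C(C)C2=O)C(=O)O1 | target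

**Step count**

Total steps: 10. Longest linear sequence: 6 steps (steps 1, 2, 3, 4, 8, 10).

**Steps most likely to fail**

Step 8. The risk is erosion of geometric control: the ring-locked phosphonate cannot adopt the ester conformation on which open-chain Still–Gennari selectivity rests, so the adducts may equilibrate before elimination and divert material to the (E)-alkylidene lactone. The fallback fixes the geometry in an open-chain olefination and closes the lactone afterwards; it sets out from aldehyde 8 and returns at 16. Commercial methyl bis(2,2,2-trifluoroethyl)phosphonoacetate would be alkylated with 2-(2-bromoethyl)-1,3-dioxolane (NaH, DMSO) to methyl 2-[bis(2,2,2-trifluoroethoxy)phosphoryl]-4-(1,3-dioxolan-2-yl)butanoate F1. Olefination of 8 with F1 (KN(SiMe3)2, 18-crown-6, THF, −78 °C) should give methyl (2Z,6E,10E)-2-[2-(1,3-dioxolan-2-yl)ethyl]-6,10-dimethyltetradeca-2,6,10-trien-13-ynoate F2. Aqueous acetic acid would unmask methyl (2Z,6E,10E)-6,10-dimethyl-2-(3-oxopropyl)tetradeca-2,6,10-trien-13-ynoate F3. An enantioselective Nozaki–Hiyama–Kishi addition of 2-bromopropene (CrCl2, NiCl2 cat., the chiral sulfonamide ligand enantiomer that gives the (R)-carbinol) should give methyl (2Z,6E,10E)-2-[(3R)-3-hydroxy-4-methylpent-4-en-1-yl]-6,10-dimethyltetradeca-2,6,10-trien-13-ynoate F4, which PPTS in warm toluene would lactonize to 16.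

Step 7. The risk is over-reaction at the very electrophilic phosphorus centre: displacement of trifluoroethoxide by amide base or enolate may compete with the O-to-C phosphoryl migration. The fallback builds the phosphonate into the carbon chain before the ring exists; it sets out from Grignard reagent 10 and returns at 15. Copper-catalysed acylation of 10 with 3-chloropropanoyl chloride (CuI, THF, −78 °C) would give 5-chloro-2-methylpent-1-en-3-one F5. Triethylamine would release the vinyl ketone in situ, and Michael addition of methyl bis(2,2,2-trifluoroethyl)phosphonoacetate at its unsubstituted vinyl terminus (cat. DBU, THF) should give methyl 2-[bis(2,2,2-trifluoroethoxy)phosphoryl]-6-methyl-5-oxohept-6-enoate F6. Corey–Bakshi–Shibata reduction as in step 6 should give methyl (5R)-2-[bis(2,2,2-trifluoroethoxy)phosphoryl]-5-hydroxy-6-methylhept-6-enoate F7, and PPTS-catalysed lactonization would give 15.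

Step 10. The risk is diversion of the chromium vinylcarbene and vinylketene intermediates by the pendant alkenes, by the electron-poor alkylidene lactone or by a second alkyne insertion, at the point where the alkyne is most valuable. The fallback moves the same benzannulation ahead of the fragment coupling, so that it meets only a simple epoxy enyne; it sets out from epoxide 7 (with 21 and 15) and returns at 24. Benzannulation of 7 with 21 (THF, 50 °C, then air) should give 2-[(2E,6E)-9-(3,3-dimethyloxiran-2-yl)-3,7-dimethylnona-2,6-dien-1-yl]-4-methoxy-6-methylphenol F8. Methylation (MeI, K2CO3, acetone) would give 2-[(3E,7E)-9-(2,5-dimethoxy-3-methylphenyl)-3,7-dimethylnona-3,7-dien-1-yl]-3,3-dimethyloxirane F9. Periodic acid cleavage as in step 4 would give (4E,8E)-10-(2,5-dimethoxy-3-methylphenyl)-4,8-dimethyldeca-4,8-dienal F10. Olefination with 15 as in step 8 should give (3Z,6R)-3-[(4E,8E)-10-(2,5-dimethoxy-3-methylphenyl)-4,8-dimethyldeca-4,8-dien-1-ylidene]-6-(prop-1-en-2-yl)oxan-2-one F11, and oxidative demethylation with (NH4)2Ce(NO3)6 in MeCN/H2O at 0 °C would give 24.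

**Further compounds**

F1 | step 8 | methyl 2-[bis(2,2,2-trifluoroethoxy)phosphoryl]-4-(1,3-dioxolan-2-yl)butanoate | COC(=O)C(CCC1OCCO1)P(=O)(OCC(F)(F)F)OCC(F)(F)F
F2 | step 8 | methyl (2Z,6E,10E)-2-[2-(1,3-dioxolan-2-yl)ethyl]-6,10-dimethyltetradeca-2,6,10-trien-13-ynoate | COC(=O)/C(CCC1OCCO1)=C\CC/C(C)=C/CC/C(C)=C/CC#C
F3 | step 8 | methyl (2Z,6E,10E)-6,10-dimethyl-2-(3-oxopropyl)tetradeca-2,6,10-trien-13-ynoate | COC(=O)/C(CCC=O)=C\CC/C(C)=C/CC/C(C)=C/CC#C
F4 | step 8 | methyl (2Z,6E,10E)-2-[(3R)-3-hydroxy-4-methylpent-4-en-1-yl]-6,10-dimethyltetradeca-2,6,10-trien-13-ynoate | COC(=O)/C(CC[C@@H](O)C(C)=C)=C\CC/C(C)=C/CC/C(C)=C/CC#C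
F5 | step 7 | 5-chloro-2-methylpent-1-en-3-one | C=C(C)C(=O)CCCl
F6 | step 7 | methyl 2-[bis(2,2,2-trifluoroethoxy)phosphoryl]-6-methyl-5-oxohept-6-enoate | COC(=O)C(CCC(=O)C(C)=C)P(=O)(OCC(F)(F)F)OCC(F)(F)F
F7 | step 7 | methyl (5R)-2-[bis(2,2,2-trifluoroethoxy)phosphoryl]-5-hydroxy-6-methylhept-6-enoate | COC(=O)C(CC[C@@H](O)C(C)=C)P(=O)(OCC(F)(F)F)OCC(F)(F)F
F8 | step 10 | 2-[(2E,6E)-9-(3,3-dimethyloxiran-2-yl)-3,7-dimethylnona-2,6-dien-1-yl]-4-methoxy-6-methylphenol | CC1(C)OC1CC/C(C)=C/CC/C(C)=C/Cc1cc(OC)cc(C)c1O
F9 | step 10 | 2-[(3E,7E)-9-(2,5-dimethoxy-3-methylphenyl)-3,7-dimethylnona-3,7-dien-1-yl]-3,3-dimethyloxirane | CC1(C)OC1CC/C(C)=C/CC/C(C)=C/Cc1cc(OC)cc(C)c1OC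
F10 | step 10 | (4E,8E)-10-(2,5-dimethoxy-3-methylphenyl)-4,8-dimethyldeca-4,8-dienal | O=CCC/C(C)=C/CC/C(C)=C/Cc1cc(OC)cc(C)c1OC
F11 | step 10 | (3Z,6R)-3-[(4E,8E)-10-(2,5-dimethoxy-3-methylphenyl)-4,8-dimethyldeca-4,8-dien-1-ylidene]-6-(prop-1-en-2-yl)oxan-2-one | C=C(C)[C@H]1CC/C(=C/CC/C(C)=C/CC/C(C)=C/Cc2cc(OC)cc(C)c2OC)C(=O)O1
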